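I started from a small charge of X and asked what share of its percentage of G stays when the charge is larger.

in all of them: D 73 mM (held)

| flask | X | remark | time |
|---|---|---|---|
| epsilon | 0.59 M (fed, over 1.0 h) | run made earlier; the fed solution adds 0.20 times the starting volume |  |
| delta | 0.92 M (fed, over 1.0 h) | run made earlier; the fed solution adds 0.20 times the starting volume |  |
| flask | 0.42 M (fed, over 1.0 h) | the fed solution adds 0.20 times the starting volume | 10 h |

| run | time / h | G / % |
|---|---|---|
| epsilon | 1.50 | 3.2 |
| epsilon | 2.50 | 8.4 |
| epsilon | 4.00 | 13.6 |
| epsilon | 5.00 | 15.6 |
| epsilon | 8.00 | 16.5 |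
| delta | 1.50 | 2.9 |
| delta | 2.50 | 7.5 |
| delta | 4.00 | 11.0 |
| delta | 5.00 | 12.8 |
| delta | 8.00 | 13.7 |

(each reading ± 0.3 percentage points)

- the best time, 10 h at the latest, for G
- the amount of G, in percent of the X charged, at that time
- earliest time at which at least nineteen twentieths of that best amount are there
- latest time at which they still are

- every charge counts on the volume at the start, and the solution that is fed holds the whole dose
- at the start none of D is in solution

At 8.00 h the epsilon run held 16.5 % of its charge as G and the delta run, on the larger charge, held less, at 13.7 %. I assumed that the reciprocal of the percentage climbs in a straight line with the charge. The two readings, with their scatter, then give a halving charge of 1.02 M, the charge at which the percentage of G stands at half its small-charge value. That small-charge value comes out at 26.0 %. On that assumption, at that time and with D and the feed as in the two runs, the share left at a given charge is one over one plus the charge divided by the halving charge. At 0.42 M this share is 70.9 %, so I reckoned the flask at 18.4 %.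

The weak link was the time, since 8.00 h need not be the peak. I repeated the reckoning on the pair at 5.00 h, 15.6 % and 12.8 %. They give a halving charge of 0.919 M and 17.6 % for the flask at that time, which is 95.7 % of my figure. So I committed to about 18.4 % as the top, with the level asked for reached near 5.00 h and the peak left open between the two times.

The forecast gave 18.5 % at 10 h, open from 5.3 h to 10 h, though it allowed that “a shallow maximum a little earlier is possible”.

The flask peaked at 6.54 h with 18.1 %, and stayed at the level asked for from 5.10 h to 8.28 h.

    2 L → Q (k = 3.49 × 10⁻⁴ M⁻¹ s⁻¹)
    G → Z (k = 6.11 × 10⁻⁵ s⁻¹)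
    J + L → G (k = 0.00323 M⁻¹ s⁻¹)
    X → L (k = 6.03 × 10⁻⁵ s⁻¹)
    D ⇌ J, rate k5*(csat - [J]) (kL = 2.92 × 10⁻⁴ s⁻¹)
    L → E (k = 1.36 × 10⁻⁴ s⁻¹)

At that peak the flask held Z at 15.3 % of the X charged. The flask's peak is 69.6 % of my small-charge value, against a share left of 70.9 %. For the neighbouring flask with 1.1 M of X the share left is 48.2 %, which makes 12.5 %, and that flask's best was 13.1 %.

The numbers in the tables were computed for an exercise; noise was put on by code.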